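The data were generated by integration with made-up constants, and the scatter is random.

In the south run Z loses half of what it holds in less time than the 12 min asked about: it falls from 78% at 0.667 min to 39% at 2.50 min, so its half-life τ reads 1.83 min.

| flask | Z | X | D | remark | time |
|---|---|---|---|---|---|
| south | 0.40 M | 10 mol% | 22 mM | the very flask that is asked about, followed so far |  |
| flask | 0.40 M | 10 mol% | 22 mM |  | 12 min |

south run (percent of the Z charged)

| time / min | J / % | Z / % |
|---|---|---|
| 0.200 | 10 | 87 |
| 0.667 | 22 | 78 |
| 1.00 | 29 | 70 |
| 1.50 | 39 | 57 |
| 2.50 | 57 | 39 |

(each reading ± 2 percentage points)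

* average number of monomer units in a chain (chains begun, living or dead) at 12 min
* part of the Z that has reacted at 12 min

- the average divides the monomer in chains by the number of chains begun, living and dead together
- what was read earlier has a scatter of 2 percentage points, one standard deviation
- candidate steps: Z + X -> G + J; Z + G -> J + G; G + Z -> L; X + D -> Q
- the earlier runs do not show the number of chains; that part of a forecast is a guess

Counting half-lives gives n, the time over τ, and Z left is what n halvings leave. For c, the part of the Z that has reacted, τ need not be known well: at 2.75 min the count still leaves 4.83% of the Z. For dp, the average number of monomer units in a chain, the number of chains must be known well, and that number is a guess. Chains start from X, the initiator, and D can remove X. If D takes none, 40.0 mM of chains give about 10.0 units each. If D takes its full charge, 18.0 mM of chains give longer ones. This reckoning takes the full charge: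

n = 6.55, Z left = 1.07%, c = 98.9%

dp = 22.0

κ = ln(2)/(τ·[G]) = 21.0 L mol⁻¹ min⁻¹

Here κ is the pseudo-first-order decay of Z per unit of living end G, with [G] taken as the 18.0 mM of chains, so that n = time·κ·[G]/ln(2).

The forecast gives c = 97% (90% to 99.7%) and dp = 17 (10 to 23), each below this reckoning's value: “D is probably mostly effective”.

The flask gives c = 97.9% and dp = 21.2.

    Z + X → G + J (k = 0.466 L mol⁻¹ s⁻¹)
    Z + G → J + G, rate k2*[G]*[Z] (k = 0.327 L mol⁻¹ s⁻¹)
    G + Z → L (k = 0.00256 L mol⁻¹ s⁻¹)
    X + D → Q (k = 39.8 L mol⁻¹ s⁻¹)

At 12 min the flask holds G at 0.0155 M, and κ turns that into n = 5.64, with 2.01% of the Z left against 2.12% found. The neighbour charged with 0.16 M of Z holds G at 0.00150 M at that time. The same count there gives n = 0.545 and leaves 68.5% of its Z. That neighbour reaches dp = 28.0, with Z found at 66.4%.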